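**Retrosynthetic overview**
1. The vinyl group comes from a terminal alkyne (semi-hydrogenation, last step).
2. The 13-membered ring and the keto-lactam are closed together by an NHC-catalysed acyl-anion (Stetter) addition of the core aldehyde carbon to the enone carbon alpha to the amide of a ring-opened 5-hydroxypyrrolinone.
3. The cyclopentane and cyclohexene rings form together by an intramolecular Diels–Alder reaction of an (E,Z)-dienyne with a γ-aryloxy enal; the alkynyl group sits "inside" on the diene.
4. The Diels–Alder precursor comes from a trans-cyclohexane aldehyde/ester by Wittig and Peterson olefination (diene) and by asymmetric alkenylation then Mitsunobu etherification (dienophile and aryl ether).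
5. The dimethylcyclohexane is made first by an auxiliary-controlled Diels–Alder reaction, hydrogenation and methanolysis/epimerisation. Ring order: cyclohexane, then cyclopentane + cyclohexene, then macrocycle + hydroxylactam.

Assumptions: the l-menthol-derived (5R)-5-menthyloxyfuranone dienophile is bought (otherwise two steps from furfural and l-menthol). The hemiaminal carbon of the hydroxypyrrolinone fragment is racemic, is left unspecified in the SMILES of the intermediates that carry it, and settles in the macrocyclisation step.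

**Step 1**
Reactants: 1 furan; 2 4-hydroxybenzyl alcohol
Product: 3 4-(furan-2-ylmethyl)phenol
Conditions: 1 (10 equiv), TsOH·H2O (5 mol%), HFIP, 0 → 23 °C
Reagents that add atoms: none
Why: Friedel–Crafts benzylation, in which acid ionises the para-hydroxybenzylic alcohol to a quinone-methide-type cation that the excess furan traps at C2 (no stereocentre).

**Step 2**
Reactants: 3 4-(furan-2-ylmethyl)phenol
Product: 6 rac-5-hydroxy-5-(4-hydroxybenzyl)-1,5-dihydro-2H-pyrrol-2-one, via hydroperoxide 4 (not isolated), via methoxybutenolide 5 (not isolated)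
Conditions: O2, hν (visible), tetraphenylporphyrin (1 mol%), MeOH/CH2Cl2, −78 °C; then NH3 (7 M in MeOH), −78 → 23 °C
Reagents that add atoms: dioxygen (O=O); ammonia (N)
Why: Furan photooxygenation, in which singlet-oxygen [4+2] addition and methanolysis give 4, ammonia effects the Kornblum–DeLaMare dehydration to pseudo-ester 5 and then opens it to the (Z)-4-oxo-enamide, which closes to the hemiaminal lactam (its stereocentre is formed racemic and set later).

**Step 3**
Reactants: 7 (E)-2-methylpenta-1,3-diene; 8 (5R)-5-[(1R,2S,5R)-menthyloxy]furan-2(5H)-one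
Product: 9 (3R)-3-[(1R,2S,5R)-menthyloxy]-5,7-dimethyl-3a,4,7,7a-tetrahydroisobenzofuran-1(3H)-one (cis-fused; 7-methyl cis to the lactone ring; menthyloxy trans to C4)
Conditions: 7 (3 equiv), toluene, 115 °C, sealed tube
Reagents that add atoms: none
Why: Auxiliary-controlled Diels–Alder reaction in which the diene adds anti to the menthyloxy group and endo, with its CH2 terminus on the lactone β-carbon (both methyl groups favour this orientation), which fixes the two ring-fusion carbons and the C-methyl carbon all-cis as one enantiomer.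

**Step 4**
Reactants: 9 Diels–Alder adduct
Product: 10 (3R)-3-[(1R,2S,5R)-menthyloxy]-5,7-dimethylhexahydroisobenzofuran-1(3H)-one (cis-fused; both methyl groups cis to the lactone ring)
Conditions: H2 (1 atm), PtO2 (5 mol%), EtOAc, 23 °C
Reagents that add atoms: none
Why: Heterogeneous hydrogenation takes place on the convex face of the cis-fused bicycle, anti to the lactone ring and the allylic methyl group, so the new methyl-bearing centre is cis to the existing methyl group.

**Step 5**
Reactants: 10 saturated lactone acetal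
Product: 11 methyl (1R,2R,4R,6S)-2-formyl-4,6-dimethylcyclohexane-1-carboxylate (all substituents equatorial)
Conditions: NaOMe (0.3 equiv), MeOH, 0 → 23 °C
Reagents that add atoms: methanol (CO)
Why: Transesterification of the pseudo-ester, in which methoxide opens the lactone, the hemiacetal alkoxide collapses to the aldehyde with loss of menthoxide, and reversible enolisation epimerises the ester-bearing carbon to the all-equatorial (trans,trans) isomer.

**Step 6**
Reactants: 11 aldehyde ester; 12 (triphenylphosphoranylidene)acetaldehyde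
Product: 13 methyl 4,6-dimethyl-2-[(E)-3-oxoprop-1-enyl]cyclohexane-1-carboxylate (ring stereocentres as in 11)
Conditions: 12 (1.2 equiv), toluene, 80 °C
Reagents that add atoms: none
Why: Wittig olefination with a stabilised ylide reacts only at the aldehyde and gives the (E)-enal; no stereocentre is touched.

**Step 7**
Reactants: 13 enal ester; 14 1,3-bis(triisopropylsilyl)propyne
Product: 16 methyl 2-[(1E,3Z)-hexa-1,3-dien-5-ynyl]-4,6-dimethylcyclohexane-1-carboxylate (ring stereocentres as in 11), via silyl dienyne ester 15 (not isolated)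
Conditions: 14, n-BuLi, THF, −20 °C; 13, −78 → 0 °C; then TBAF, THF, 0 → 23 °C
Reagents that add atoms: none
Why: Peterson olefination with the lithiated bis-silylpropyne adds 1,2 to the enal and eliminates silanolate to give the (Z)-enyne selectively (the bulky silyl groups control the β-oxidosilane geometry), and fluoride then cleaves the alkynyl C–Si bond.

**Step 8**
Reactants: 16 dienyne ester
Product: 17 2-[(1E,3Z)-hexa-1,3-dien-5-ynyl]-4,6-dimethylcyclohexane-1-carbaldehyde (ring stereocentres as in 11)
Conditions: i-Bu2AlH (1.1 equiv), CH2Cl2, −78 °C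
Reagents that add atoms: none
Why: Partial ester reduction, in which the tetrahedral aluminium hemiacetal of the hindered ester is stable at −78 °C and releases the aldehyde on work-up; the α-centre is already the thermodynamic one.

**Step 9**
Reactants: 17 dienyne aldehyde; 18 3,3-diethoxyprop-1-yne
Product: 20 (4S,2E)-4-{2-[(1E,3Z)-hexa-1,3-dien-5-ynyl]-4,6-dimethylcyclohexyl}-4-hydroxybut-2-enal (ring stereocentres as in 11), via hydroxy acetal 19 (not isolated)
Conditions: 18, Cp2Zr(H)Cl, CH2Cl2, 23 °C; Me2Zn, toluene, −65 °C; (−)-MIB (10 mol%), 17, −30 → 0 °C; then 1 M HCl, THF, 23 °C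
Reagents that add atoms: water (O)
Why: Hydrozirconation, zirconium-to-zinc transmetalation and amino-alcohol-catalysed alkenylzinc addition, in which (−)-MIB directs the (E)-alkenyl group to the Si face of the aldehyde to give the (S)-carbinol under reagent control (the Felkin bias of the ring is weak), and the acidic work-up hydrolyses the unsaturated acetal.

**Step 10**
Reactants: 20 (S)-hydroxy enal; 6 rac-5-hydroxy-5-(4-hydroxybenzyl)-1,5-dihydro-2H-pyrrol-2-one
Product: 21 (4R,2E)-4-{2-[(1E,3Z)-hexa-1,3-dien-5-ynyl]-4,6-dimethylcyclohexyl}-4-{4-[(2-hydroxy-5-oxo-2,5-dihydro-1H-pyrrol-2-yl)methyl]phenoxy}but-2-enal (ring stereocentres as in 11; two epimers at the hemiaminal carbon)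
Conditions: 6 (1.5 equiv), PPh3, DIAD, THF, 0 → 23 °C
Reagents that add atoms: none
Why: Mitsunobu etherification, in which the phenol (the only pronucleophile acidic enough) displaces the activated allylic alcohol by SN2 with inversion, giving the (R)-aryl ether that matches the target; SN2′ attack is disfavoured because it would place the nucleophile alpha to the formyl group.

**Step 11**
Reactants: 21 aryl ether trienyne
Product: 22 2-ethynyl-6,8-dimethyl-9-{4-[(2-hydroxy-5-oxo-2,5-dihydro-1H-pyrrol-2-yl)methyl]phenoxy}-2,4a,4b,5,6,7,8,8a,9,9a-decahydro-1H-fluorene-1-carbaldehyde (ring stereocentres as in 24)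
Conditions: toluene (0.005 M), BHT (cat.), 120 °C, sealed tube
Reagents that add atoms: none
Why: Intramolecular Diels–Alder reaction through the formyl-endo transition state of the (E)-enal gives the trans ring fusion with the formyl group trans to it, the diene adds on the face that keeps the new rings anti to the chair cyclohexane (no bay interaction; the same substitution pattern is known to cyclise this way for the 6-5-6 core of this family), and the small alkynyl group on the (Z)-terminus ends trans to the ring-fusion bond, which is the configuration of the vinyl-bearing carbon.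

**Step 12**
Reactants: 22 tricyclic aldehyde
Product: 23 didehydro derivative of the target (24 with ethynyl in place of vinyl)
Conditions: 3-benzyl-5-(2-hydroxyethyl)-4-methylthiazolium chloride (30 mol%), Et3N (2 equiv), 1,4-dioxane (0.002 M, slow addition), 80 °C
Reagents that add atoms: none
Why: Proposed new method: the thiazolylidene turns the aldehyde into a Breslow acyl-anion equivalent, base-mediated ring–chain tautomerism of the hydroxypyrrolinone exposes the (Z)-4-oxo-enamide whose carbon beta to the ketone (alpha to the amide) is attacked intramolecularly, and the 1,4-diketo amide re-closes to the hydroxylactam, so the lactam C3 and hemiaminal centres settle under thermodynamic control (β-keto lactam enolisation, ring–chain tautomerism) in the strained [13]paracyclophane; the closest known reactions are the intramolecular Stetter reaction of aliphatic aldehydes onto enones and Stetter additions to fumarate-type acceptors.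

**Step 13**
Reactants: 23 macrocyclic alkyne
Product: 24 target
Conditions: H2 (1 atm), Pd/CaCO3 poisoned with Pb(OAc)2, quinoline, EtOAc, 23 °C
Reagents that add atoms: none
Why: Lindlar-type semi-hydrogenation reduces the terminal alkyne to the vinyl group and leaves the hindered ring alkene and all stereocentres untouched.

**Compound list**
1 | furan | c1ccoc1 | starting material
2 | 4-hydroxybenzyl alcohol | OCc1ccc(O)cc1 | starting material
3 | 4-(furan-2-ylmethyl)phenol | Oc1ccc(Cc2ccco2)cc1 | intermediate
4 | 2-hydroperoxy-5-(4-hydroxybenzyl)-5-methoxy-2,5-dihydrofuran (diastereomer mixture) | COC1(Cc2ccc(O)cc2)C=CC(OO)O1 | intermediate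
5 | 5-(4-hydroxybenzyl)-5-methoxyfuran-2(5H)-one (racemic) | COC1(Cc2ccc(O)cc2)C=CC(=O)O1 | intermediate
6 | rac-5-hydroxy-5-(4-hydroxybenzyl)-1,5-dihydro-2H-pyrrol-2-one | O=C1C=CC(O)(Cc2ccc(O)cc2)N1 | intermediate
7 | (E)-2-methylpenta-1,3-diene | C/C=C/C(C)=C | starting material
8 | (5R)-5-[(1R,2S,5R)-menthyloxy]furan-2(5H)-one | C[C@@H]1CC[C@H]([C@@H](C1)O[C@@H]1OC(=O)C=C1)C(C)C | starting material
9 | (3R)-3-[(1R,2S,5R)-menthyloxy]-5,7-dimethyl-3a,4,7,7a-tetrahydroisobenzofuran-1(3H)-one, cis-fused, 7-methyl cis to the lactone, menthyloxy trans to C4 | C[C@@H]1CC[C@H]([C@@H](C1)O[C@@H]1OC(=O)[C@H]2[C@@H](C)C=C(C)C[C@@H]12)C(C)C | intermediate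
10 | (3R)-3-[(1R,2S,5R)-menthyloxy]-5,7-dimethylhexahydroisobenzofuran-1(3H)-one, cis-fused, both methyl groups cis to the lactone | C[C@@H]1CC[C@H]([C@@H](C1)O[C@@H]1OC(=O)[C@H]2[C@@H](C)C[C@@H](C)C[C@@H]12)C(C)C | intermediate
11 | methyl (1R,2R,4R,6S)-2-formyl-4,6-dimethylcyclohexane-1-carboxylate | O=C[C@@H]1C[C@H](C)C[C@H](C)[C@H]1C(=O)OC | intermediate
12 | (triphenylphosphoranylidene)acetaldehyde | O=CC=P(c1ccccc1)(c1ccccc1)c1ccccc1 | starting material
13 | methyl 4,6-dimethyl-2-[(E)-3-oxoprop-1-enyl]cyclohexane-1-carboxylate, ring stereocentres as in 11 | O=C/C=C/[C@@H]1C[C@H](C)C[C@H](C)[C@H]1C(=O)OC | intermediate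
14 | 1,3-bis(triisopropylsilyl)propyne | CC(C)[Si](C(C)C)(C(C)C)CC#C[Si](C(C)C)(C(C)C)C(C)C | starting material
15 | methyl 4,6-dimethyl-2-[(1E,3Z)-6-(triisopropylsilyl)hexa-1,3-dien-5-ynyl]cyclohexane-1-carboxylate, ring stereocentres as in 11 | CC(C)[Si](C(C)C)(C(C)C)C#C/C=C\C=C\[C@@H]1C[C@H](C)C[C@H](C)[C@H]1C(=O)OC | intermediate
16 | methyl 2-[(1E,3Z)-hexa-1,3-dien-5-ynyl]-4,6-dimethylcyclohexane-1-carboxylate, ring stereocentres as in 11 | C#C/C=C\C=C\[C@@H]1C[C@H](C)C[C@H](C)[C@H]1C(=O)OC | intermediate
17 | 2-[(1E,3Z)-hexa-1,3-dien-5-ynyl]-4,6-dimethylcyclohexane-1-carbaldehyde, ring stereocentres as in 11 | C#C/C=C\C=C\[C@@H]1C[C@H](C)C[C@H](C)[C@H]1C=O | intermediate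
18 | 3,3-diethoxyprop-1-yne | C#CC(OCC)OCC | starting material
19 | (1S,2E)-4,4-diethoxy-1-{2-[(1E,3Z)-hexa-1,3-dien-5-ynyl]-4,6-dimethylcyclohexyl}but-2-en-1-ol, ring stereocentres as in 11 | C#C/C=C\C=C\[C@@H]1C[C@H](C)C[C@H](C)[C@H]1[C@@H](O)/C=C/C(OCC)OCC | intermediate
20 | (4S,2E)-4-{2-[(1E,3Z)-hexa-1,3-dien-5-ynyl]-4,6-dimethylcyclohexyl}-4-hydroxybut-2-enal, ring stereocentres as in 11 | C#C/C=C\C=C\[C@@H]1C[C@H](C)C[C@H](C)[C@H]1[C@@H](O)/C=C/C=O | intermediate
21 | (4R,2E)-4-{2-[(1E,3Z)-hexa-1,3-dien-5-ynyl]-4,6-dimethylcyclohexyl}-4-{4-[(2-hydroxy-5-oxo-2,5-dihydro-1H-pyrrol-2-yl)methyl]phenoxy}but-2-enal, ring stereocentres as in 11, epimers at the hemiaminal carbon | C#C/C=C\C=C\[C@@H]1C[C@H](C)C[C@H](C)[C@H]1[C@H](Oc1ccc(CC2(O)C=CC(=O)N2)cc1)/C=C/C=O | intermediate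
22 | 2-ethynyl-6,8-dimethyl-9-{4-[(2-hydroxy-5-oxo-2,5-dihydro-1H-pyrrol-2-yl)methyl]phenoxy}-2,4a,4b,5,6,7,8,8a,9,9a-decahydro-1H-fluorene-1-carbaldehyde, ring stereocentres as in 24, epimers at the hemiaminal carbon | C#C[C@@H]1C=C[C@H]2[C@@H]3C[C@H](C)C[C@H](C)[C@H]3[C@H](Oc3ccc(CC4(O)C=CC(=O)N4)cc3)[C@@H]2[C@H]1C=O | intermediate
23 | didehydro derivative of the target (ethynyl in place of vinyl, all stereocentres as in 24) | C#C[C@@H]1C=C[C@H]2[C@@H]3C[C@H](C)C[C@H](C)[C@H]3[C@@H]3Oc4ccc(cc4)C[C@@]4(O)C[C@H](C(=O)N4)C(=O)[C@@H]1[C@H]23 | intermediate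
24 | target | C=C[C@@H]1C=C[C@H]2[C@@H]3C[C@H](C)C[C@H](C)[C@H]3[C@@H]3Oc4ccc(cc4)C[C@@]4(O)C[C@H](C(=O)N4)C(=O)[C@@H]1[C@H]23 | target

**Step count and risks**
Total: 13 steps (2 for phenol fragment 6, 11 in the main line). Longest linear sequence: 11 steps (7 + 8 → 24, steps 3–13).

Step 12 is the most likely to fail: the [13]paracyclophane is strained, the aldehyde is hindered, and the acceptor is only available through ring–chain tautomerism. The fallback keeps the acyl-anion C–C bond but forms it between two free fragments and closes the ring at the aryl ether. It sets out from 17. Alkenylation as in step 9 but with (+)-MIB gives the (R)-configured epimeric hydroxy enal F1. Me2AlCl (2.2 equiv, CH2Cl2, −78 → 23 °C) cyclises its aluminium alkoxide to tricyclic hydroxy aldehyde F2, whose carbinol carbon already has the configuration of 24. Maleimide and 4-BrC6H4CH2MgBr (2.2 equiv, THF, −78 °C) give bromobenzyl hydroxypyrrolinone F3. An intermolecular thiazolium-catalysed Stetter reaction of F2 with F3 (reagents of step 12, 0.2 M) gives seco-bromide F4. Intramolecular C–O coupling (CuI, 3,4,7,8-tetramethyl-1,10-phenanthroline, Cs2CO3, toluene, 110 °C, 0.002 M) closes the ring with retention at the carbinol carbon and comes back to the route at 23.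

Step 11 is second: a (Z)-substituted diene terminus slows the cycloaddition, and heat may erode selectivity or damage the γ-aryloxy enal. The fallback reduces the alkyne first and runs the cycloaddition cold under Lewis-acid activation. It sets out from 21. Semi-hydrogenation under the conditions of step 13 gives (Z)-triene F5. Me2AlCl (3.5 equiv, the first two consumed by the O–H and N–H groups; CH2Cl2, −78 → −20 °C) cyclises it, well below the temperature at which a (Z)-hexatriene electrocyclises, to vinyl tricycle F6. Step 12 applied to F6 comes back to the route at 24.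

Step 10 is third: the carbinol is flanked by a branched ring carbon, so elimination to the dienal can outrun substitution. The fallback makes the ether with net retention through a π-allyl complex. It sets out from 17. Alkenylation as in step 9 but with (+)-MIB and a neutral work-up gives epimeric hydroxy acetal F7. Methyl chloroformate and pyridine (CH2Cl2, 0 °C) give allylic carbonate F8. Pd2(dba)3 (2.5 mol%), PPh3 and phenol 6 (THF, 23 °C) give aryl ether acetal F9 by double inversion, with attack at the allyl terminus remote from the acetal. 1 M HCl in THF then comes back to the route at 21.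

**Further compounds**
F1 | step 12 | (4R,2E)-4-{2-[(1E,3Z)-hexa-1,3-dien-5-ynyl]-4,6-dimethylcyclohexyl}-4-hydroxybut-2-enal (carbinol epimer of 20) | C#C/C=C\C=C\[C@@H]1C[C@H](C)C[C@H](C)[C@H]1[C@H](O)/C=C/C=O
F2 | step 12 | 2-ethynyl-9-hydroxy-6,8-dimethyl-2,4a,4b,5,6,7,8,8a,9,9a-decahydro-1H-fluorene-1-carbaldehyde, ring stereocentres as in 24 | C#C[C@@H]1C=C[C@H]2[C@@H]3C[C@H](C)C[C@H](C)[C@H]3[C@H](O)[C@@H]2[C@H]1C=O
F3 | step 12 | rac-5-(4-bromobenzyl)-5-hydroxy-1,5-dihydro-2H-pyrrol-2-one | O=C1C=CC(O)(Cc2ccc(Br)cc2)N1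
F4 | step 12 | 3-[(2-ethynyl-9-hydroxy-6,8-dimethyl-decahydro-1H-fluoren-1-yl)carbonyl]-5-(4-bromobenzyl)-5-hydroxypyrrolidin-2-one, core stereocentres as in 24, lactam centres as a mixture | C#C[C@@H]1C=C[C@H]2[C@@H]3C[C@H](C)C[C@H](C)[C@H]3[C@H](O)[C@@H]2[C@H]1C(=O)C1CC(O)(Cc2ccc(Br)cc2)NC1=O
F5 | step 11 | (4R,2E)-4-{2-[(1E,3Z)-hexa-1,3,5-trienyl]-4,6-dimethylcyclohexyl}-4-{4-[(2-hydroxy-5-oxo-2,5-dihydro-1H-pyrrol-2-yl)methyl]phenoxy}but-2-enal | C=C/C=C\C=C\[C@@H]1C[C@H](C)C[C@H](C)[C@H]1[C@H](Oc1ccc(CC2(O)C=CC(=O)N2)cc1)/C=C/C=O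
F6 | step 11 | 2-vinyl analogue of 22 | C=C[C@@H]1C=C[C@H]2[C@@H]3C[C@H](C)C[C@H](C)[C@H]3[C@H](Oc3ccc(CC4(O)C=CC(=O)N4)cc3)[C@@H]2[C@H]1C=O
F7 | step 10 | (1R,2E)-4,4-diethoxy-1-{2-[(1E,3Z)-hexa-1,3-dien-5-ynyl]-4,6-dimethylcyclohexyl}but-2-en-1-ol (carbinol epimer of 19) | C#C/C=C\C=C\[C@@H]1C[C@H](C)C[C@H](C)[C@H]1[C@H](O)/C=C/C(OCC)OCC
F8 | step 10 | methyl carbonate of F7 | C#C/C=C\C=C\[C@@H]1C[C@H](C)C[C@H](C)[C@H]1[C@H](OC(=O)OC)/C=C/C(OCC)OCC
F9 | step 10 | diethyl acetal of 21 | C#C/C=C\C=C\[C@@H]1C[C@H](C)C[C@H](C)[C@H]1[C@H](Oc1ccc(CC2(O)C=CC(=O)N2)cc1)/C=C/C(OCC)OCC
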